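The earlier runs and the new flask were computed for substances that don't exist, and the scatter is random.

In the elm run the isomer of the product rose late on by 0.00700 /min of the charge, more slowly than the 0.0120 /min of the maple run, and the two recipes differ in impurity.

all flasks: free catalyst 10 mM

| flask | starting material | impurity | remark | time |
|---|---|---|---|---|
| elm | 2 M | 10 mM | the very flask that is asked about, followed so far |  |
| maple | 2 M | 6.7 mM | run made earlier |  |
| flask | 2.0 M | 10 mM |  | 30 min |

| run | time / min | target / % | isomer of the product / % | starting material / % |
|---|---|---|---|---|
| elm | 2.50 | 43.5 | 5.4 | 50.8 |
| elm | 5.00 | 47.5 | 8.4 | 43.6 |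
| elm | 6.00 | 47.2 | 9.4 | 43.9 |
| elm | 10.0 | 46.4 | 12.2 | 42.3 |
| maple | 1.50 | 36.6 | 4.8 | 58.8 |
| maple | 4.00 | 46.2 | 9.5 | 44.3 |
| maple | 8.00 | 45.3 | 13.7 | 40.2 |
| maple | 12.0 | 43.1 | 18.5 | 38.7 |

(readings scatter by 0.3 percentage points)

- share of target in target plus isomer of the product at 2.0 s
- share of target in target plus isomer of the product at 30 min
- which of target and isomer of the product there is more of at 30 min

I supposed that impurity removes free catalyst one for one, a second-order loss, so that maple keeps a share of 33.0%. In elm, with equal charges, the share falls as tau/(tau+t). Elm's earlier slope, 0.0120 /min, matches maple's late one, so I set elm's share equal to maple's at that interval's midpoint, which reads tau as 1.85 min. Integrating the share gives the catalyst dose, minutes at full charge, tau times the logarithm of (tau+t)/tau: 5.26 min for elm at 30 min.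

Two extreme versions of elm bound the end. If the whole late slope follows the free catalyst, the isomer of the product reaches 19.0%. If the whole slope is a constant leak, it reaches 26.2%. A mixture of both parts lies between them. Target keeps 52.3% of the remainder, so even at the upper bound it stays ahead, 38.6%. My tau took the slopes as wholly following the free catalyst, and the readings do not divide them between that part and a leak, so going a quarter of the way up was a judgement and not a reading: 20.8% isomer of the product, a target share of 66.6%. For the early time I took maple's earliest share, 88.4%.

The forecast said 91% and 66%, “so target still leads”. The flask gave 88.8% and 66.6%, with target at 41.4% and isomer of the product at 20.7%.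

    isomer of the product + free catalyst ⇌ starting material + free catalyst, rate k1*[free catalyst]*[isomer of the product] forward; the back reaction follows from the equilibrium constant (k = 1.40 /M/min)
    free catalyst + impurity → spent catalyst (k = 90.0 /M/min)
    starting material ⇌ target (K = 1.10, k = 0.450 /min)
    target ⇌ isomer of the product (K = 3.70, k = 0.00850 /min)

With the rate constant of the impurity step in the scheme, tau is 1/(k[free catalyst]) = 1.11 min, and the dose of the flask at 30 min is 3.70 min. With 0.040 M of impurity in the neighbouring flask, the dose is tau times the logarithm of [impurity]/([impurity]−[free catalyst]), using the charges: 0.320 min, less than in the flask. In the neighbouring flask, free catalyst ended at 0% and impurity at 75.0% of its charge. The isomer of the product in the neighbouring flask fell in a smaller proportion than the dose, ending at 12.9% beside target at 45.4%, a target share of 77.8%.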